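**Two questions.** Two numbers are asked of this flask, and one count serves both: turnovers, a rate coefficient times the run time.

Z 0.40 M; time 4.0 h

    E + E ⇌ E2 (K1 = 0.39 /M, k1 = 7.6 × 10⁻⁴ /M/s)
    Z ⇌ E, rate k2*(cs2 - [E]) while solid is left; crystals form when [E] > cs2 (cs2 = 0.27 M, k2 = 9.4 × 10⁻⁵ /s)

1. how much E2 there is at 4.0 h, in percent of the Z charged
2. concentration of E in solution at 4.0 h, in percent of saturation

- percentages count the Z that a species holds: one E2 counts as two
- for a step with 2 of a species take k times the square, and two of it per event
- solid, in amounts per volume of the solution: Z
- at the start none of Z is in solution
- E means what is dissolved; the solid is not counted in it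
- run time (flask): 4.0 h

**Which numbers matter.** In the flask, the decay of E2 runs 28.1 turnovers, far more than one, so an error in k1 leaves E2 at K1 times the square of E. The charge has to be known well: saturation holds 0.327 M of Z, less than the 0.40 M charged, so solid remains and the charge enters as the divisor of y, where a relative error in it passes over undiminished. Dissolution, the rate-limiting step, runs 1.35 turnovers, the coefficient of step 2 times the run time, fewer than for the decay, so errors in k2 or the time pass into E. The solubility and K1 matter too.

**My reckoning.** Setting aside the Z held in E2, the gap to saturation shrinks by a factor e per turnover, to 25.8%. E is then 0.200 M, which gives sat 74.2% and y 7.82%.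

**The forecast.** It says 6.46% and 68.6%, both below my figures, on the ground “so E2 stays near equilibrium”.

**The flask.** It gives 6.45% and 68.6%. Dissolution ran throughout: half of its turnover was done by 1.45 h, at 0.490 turnovers, and 47.3% stood as solid at 4.00 h. E2 followed E meanwhile, with a relaxation half-life of 0.0767 h, shorter than the run, rising from 0.852% at 1.00 h to 2.72% at 2.00 h.

**Second flask.** The neighbour flask, charged with 0.24 M, has the same 1.35 turnovers and, by the reckoning, 0.232 M dissolved, less than its charge. By the reckoning its E is therefore unchanged and its y is 13.0%. The simulation gives 10.8%, with 12.1% still solid.

(Its constants are assumed; the result is computed.)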